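The target's decalin is disconnected at a cyclopropane-fused cyclopentanone; the route runs 11 linear steps from nerol, and step 8 is a proposed cascade that has not been demonstrated on this bond type.

Drimane numbering is used (ring A: C1–C5 and C10, with C3–OH and C4 gem-dimethyl; ring B: C5–C10; C11 is the OCH2 carbon). Ring A is disconnected to the cyclopentanone ring of a bicyclo[3.1.0]hexan-2-one in which C2 and C10 are still bonded across a cyclopropane. Because the C3 oxygen stands 1,4 to quaternary C10, Lewis-acid opening of this internal bond, with the tethered Z-alkene C8=C9 attacking C10, enlarges the five-membered ring to ring A, closes ring B and sets C10 and C9 in one operation. All stereochemistry is relayed from C5, set by an Ireland–Claisen rearrangement; scopoletin is attached last.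

Key step: step 8

Remark (reading of the target): the SMILES is read as the trans-fused decalin (3S,5S,9S,10R) in which the C3 hydroxyl and the C9 CH2OAr group are both axial and anti to the C10 methyl. This is why a Z-alkene terminator and an axial-selective ketone reduction are planned.

Remark (labels): atoms of intermediates carry the drimane number of the target atom they become. TBDPS = tert-butyldiphenylsilyl; MIB = 3-exo-morpholinoisoborneol.

Step 1
Reactants: 1 nerol, (2Z)-3,7-dimethylocta-2,6-dien-1-ol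
Product: 2 neryl TBDPS ether, tert-butyl{[(2Z)-3,7-dimethylocta-2,6-dien-1-yl]oxy}diphenylsilane
Conditions: t-BuPh2SiCl, imidazole, DMF, 0 °C → rt
Reagents that add atoms: tert-butyl(chloro)diphenylsilane, CC(C)(C)[Si](Cl)(c1ccccc1)c1ccccc1
Why: Standard silylation of a primary alcohol; the robust TBDPS ether is chosen to survive strong base, the sulfur ylide, SnCl4 and hydride until step 10.

Step 2
Reactants: 2 neryl TBDPS ether
Product: 4 (2E,6Z)-8-(TBDPSO)-2,6-dimethylocta-2,6-dienal, via (2E,6Z)-allylic alcohol 3 (not isolated)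
Conditions: SeO2 (0.3 equiv), t-BuOOH, salicylic acid (cat.), CH2Cl2, rt; then MnO2, CH2Cl2, rt
Reagents that add atoms: selenium dioxide, O=[Se]=O; tert-butyl hydroperoxide, CC(C)(C)OO
Why: Riley allylic oxidation (ene reaction then [2,3]-sigmatropic shift) should hit only the E-methyl of the terminal, more electron-rich trisubstituted alkene (the 2,3-alkene is deactivated by the allylic oxygen), and MnO2 then converts the E-allylic alcohol into the E-enal without touching either double bond.

Step 3
Reactants: 4 (2E,6Z)-8-(TBDPSO)-2,6-dimethylocta-2,6-dienal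
Product: 6 (2R,3E,7Z)-9-(TBDPSO)-3,7-dimethylnona-3,7-dien-2-yl 2-methylpropanoate, via methylzinc alkoxide 5 (not isolated)
Conditions: ZnMe2 (2 equiv), (+)-MIB (4 mol %), toluene/hexane, 0 °C; then (i-PrCO)2O, DMAP (cat.), rt
Reagents that add atoms: dimethylzinc, C[Zn]C; 2-methylpropanoic anhydride, CC(C)C(=O)OC(=O)C(C)C
Why: Amino-alcohol-catalysed enantioselective addition of a dialkylzinc to an aldehyde: the catalyst enantiomer, (+)-MIB, is chosen to deliver methyl to the Re face of the 2-methyl-enal, which sets the (R)-carbinol, and the zinc alkoxide is acylated in the same flask.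

Step 4
Reactants: 6 (2R,3E,7Z)-9-(TBDPSO)-3,7-dimethylnona-3,7-dien-2-yl 2-methylpropanoate
Product: 9 (3S,4E)-3-[(3Z)-5-(TBDPSO)-3-methylpent-3-en-1-yl]-2,2,4-trimethylhex-4-enoic acid, via silyl ketene acetal 7 (not isolated), via trimethylsilyl ester 8 (not isolated)
Conditions: LiN(i-Pr)2, THF, −78 °C; Me3SiCl/Et3N, −78 → 50 °C; aq. HCl work-up
Reagents that add atoms: none
Why: Ireland–Claisen rearrangement through a chair transition state with the carbinol methyl equatorial transfers the C–O chirality to the new C4–C5 bond (C5 becomes S) and gives the E-propenyl group; the enolate carries two methyl groups, so no enolate geometry has to be controlled.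

Step 5
Reactants: 9 (3S,4E)-3-[(3Z)-5-(TBDPSO)-3-methylpent-3-en-1-yl]-2,2,4-trimethylhex-4-enoic acid
Product: 11 (5S,6E)-5-[(3Z)-5-(TBDPSO)-3-methylpent-3-en-1-yl]-4,4,6-trimethylocta-1,6-dien-3-one, via acid chloride 10 (not isolated)
Conditions: 1-chloro-N,N,2-trimethylprop-1-en-1-amine, CH2Cl2, 0 °C → rt; then tributyl(vinyl)stannane, Pd2(dba)3 (2.5 mol %), P(2-furyl)3, THF, 50 °C
Reagents that add atoms: tributyl(vinyl)stannane, C=C[Sn](CCCC)(CCCC)CCCC
Why: The α-quaternary acid is converted into its chloride under neutral conditions (no HCl near the silyl ether and alkenes) and then undergoes Stille acylation with the vinylstannane, a coupling that tolerates hindered acyl chlorides and leaves C5 untouched.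

Step 6
Reactants: 11 (5S,6E)-5-[(3Z)-5-(TBDPSO)-3-methylpent-3-en-1-yl]-4,4,6-trimethylocta-1,6-dien-3-one
Product: 12 (4S)-4-[(3Z)-5-(TBDPSO)-3-methylpent-3-en-1-yl]-3,5,5-trimethylcyclopent-2-en-1-one
Conditions: second-generation Hoveyda–Grubbs catalyst (5 mol %), toluene, 80 °C
Reagents that add atoms: none
Why: Ring-closing metathesis: the enone vinyl group and the propenyl group close the five-membered ring (helped by the gem-dimethyl group) with loss of propene, while the remote Z-trisubstituted alkene is too hindered to compete; C5 is untouched.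

Step 7
Reactants: 12 (4S)-4-[(3Z)-5-(TBDPSO)-3-methylpent-3-en-1-yl]-3,5,5-trimethylcyclopent-2-en-1-one
Product: 13 (1S,4S,5S)-4-[(3Z)-5-(TBDPSO)-3-methylpent-3-en-1-yl]-3,3,5-trimethylbicyclo[3.1.0]hexan-2-one
Conditions: Me3S(O)I, NaH, DMSO, rt → 50 °C
Reagents that add atoms: trimethylsulfoxonium iodide, C[S+](C)(C)=O.[I-]
Why: Corey–Chaykovsky cyclopropanation (conjugate addition of the sulfoxonium ylide to C10, then 3-exo-tet closure of the enolate carbon C2 on the CH2): the ylide should add to the enone face anti to the C5 side chain, so the new CH2 (C1) ends trans to the chain, which fixes both cyclopropane stereocentres.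

Step 8
Reactants: 13 (1S,4S,5S)-4-[(3Z)-5-(TBDPSO)-3-methylpent-3-en-1-yl]-3,3,5-trimethylbicyclo[3.1.0]hexan-2-one
Product: 14 (4aR,5S,8aS)-5-[(TBDPSO)methyl]-1,1,4a,6-tetramethyl-3,4,4a,5,8,8a-hexahydronaphthalen-2(1H)-one
Conditions: SnCl4 (1.5 equiv), CH2Cl2, −78 → −20 °C
Reagents that add atoms: none
Why: Proposed new method: SnCl4 binds the C3 carbonyl and polarises the internal cyclopropane bond C2–C10 towards the fully substituted C10, which the tethered alkene attacks through C9 on the side opposite to C2 as that bond breaks, so that the five-membered ring becomes ring A (C1 now lies between C2 and C10) while the C8 cation loses H7 to give the 7,8-alkene and the tin enolate is protonated by the acid set free (net isomerisation). The closest known reaction types are the Lewis-acid opening of acylcyclopropanes with olefin participation (cyclopropyl-ketone-initiated cation–olefin cyclisation, known for external cyclopropane bonds) and the acid-induced enlargement of 5-alkylbicyclo[3.1.0]hexan-2-ones to 4-alkylcyclohexanones by cleavage of this same internal bond; the step merges the two. Ring B closes in a 6-endo-trig cation–olefin mode through a chair-like transition state, and ring A is not closed but enlarged by one atom through scission of C2–C10. C10 is set by inversion: the chain on C5 lies anti to the cyclopropane CH2 (from step 7) and reaches the rear of the C2–C10 bond, which puts the C10 methyl anti to H5 (trans-decalin), and C9 is set by the Z geometry of the alkene, which places CH2OTBDPS axial and anti to the C10 methyl. The step needs cleavage of the internal bond and not of the external C2–C1 bond, which the cation-stabilising, fully substituted C10 and the six-membered reach of the tether should secure, and it needs loss of H7 and not of a methyl hydrogen from the C8 cation, favoured by the axial H7 of the chair. Should the bond ionise before the alkene arrives, the same chair closure governed by C5 should lead to the same isomer.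

Step 9
Reactants: 14 (4aR,5S,8aS)-5-[(TBDPSO)methyl]-1,1,4a,6-tetramethyl-3,4,4a,5,8,8a-hexahydronaphthalen-2(1H)-one
Product: 15 (2S,4aR,5S,8aS)-5-[(TBDPSO)methyl]-1,1,4a,6-tetramethyl-1,2,3,4,4a,5,8,8a-octahydronaphthalen-2-ol
Conditions: Li(s-Bu)3BH, THF, −78 → 0 °C; aq. NH4Cl
Reagents that add atoms: none
Why: The bulky hydride should approach the hindered 4,4-dimethyl ketone along the equatorial direction (steric approach control), giving the axial 3S alcohol anti to the C10 methyl; the trisubstituted alkene is inert.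

Step 10
Reactants: 15 (2S,4aR,5S,8aS)-5-[(TBDPSO)methyl]-1,1,4a,6-tetramethyl-1,2,3,4,4a,5,8,8a-octahydronaphthalen-2-ol
Product: 16 (2S,4aR,5S,8aS)-5-(hydroxymethyl)-1,1,4a,6-tetramethyl-1,2,3,4,4a,5,8,8a-octahydronaphthalen-2-ol
Conditions: Bu4NF, THF, rt
Reagents that add atoms: none
Why: Fluoride cleaves the Si–O bond (strong Si–F bond) and frees the primary C11 hydroxyl; nothing else in the molecule reacts.

Step 11
Reactants: 16 (2S,4aR,5S,8aS)-5-(hydroxymethyl)-1,1,4a,6-tetramethyl-1,2,3,4,4a,5,8,8a-octahydronaphthalen-2-ol; 17 scopoletin, 7-hydroxy-6-methoxy-2H-chromen-2-one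
Product: 18 7-{[(1S,4aS,6S,8aR)-6-hydroxy-2,5,5,8a-tetramethyl-1,4,4a,5,6,7,8,8a-octahydronaphthalen-1-yl]methoxy}-6-methoxy-2H-chromen-2-one (CNP0218138.1)
Conditions: PPh3, DIAD, THF, 0 °C → rt
Reagents that add atoms: none
Why: Mitsunobu etherification: the acidic phenol displaces the primary C11 alkoxyphosphonium in an SN2 step, while the axial C3 hydroxyl next to the gem-dimethyl group is too hindered to be activated, so no stereocentre is touched.

Compound list

1 | nerol, (2Z)-3,7-dimethylocta-2,6-dien-1-ol | CC(C)=CCC/C(C)=C\CO | starting material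
2 | tert-butyl{[(2Z)-3,7-dimethylocta-2,6-dien-1-yl]oxy}diphenylsilane | CC(C)=CCC/C(C)=C\CO[Si](c1ccccc1)(c1ccccc1)C(C)(C)C | intermediate
3 | (2E,6Z)-8-(TBDPSO)-2,6-dimethylocta-2,6-dien-1-ol | OC/C(C)=C/CC/C(C)=C\CO[Si](c1ccccc1)(c1ccccc1)C(C)(C)C | intermediate
4 | (2E,6Z)-8-(TBDPSO)-2,6-dimethylocta-2,6-dienal | O=C/C(C)=C/CC/C(C)=C\CO[Si](c1ccccc1)(c1ccccc1)C(C)(C)C | intermediate
5 | methylzinc (2R,3E,7Z)-9-(TBDPSO)-3,7-dimethylnona-3,7-dien-2-olate | C[Zn]O[C@H](C)/C(C)=C/CC/C(C)=C\CO[Si](c1ccccc1)(c1ccccc1)C(C)(C)C | intermediate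
6 | (2R,3E,7Z)-9-(TBDPSO)-3,7-dimethylnona-3,7-dien-2-yl 2-methylpropanoate | CC(C)C(=O)O[C@H](C)/C(C)=C/CC/C(C)=C\CO[Si](c1ccccc1)(c1ccccc1)C(C)(C)C | intermediate
7 | trimethyl({2-methyl-1-[((2R,3E,7Z)-9-(TBDPSO)-3,7-dimethylnona-3,7-dien-2-yl)oxy]prop-1-en-1-yl}oxy)silane | CC(C)=C(O[Si](C)(C)C)O[C@H](C)/C(C)=C/CC/C(C)=C\CO[Si](c1ccccc1)(c1ccccc1)C(C)(C)C | intermediate
8 | trimethylsilyl (3S,4E)-3-[(3Z)-5-(TBDPSO)-3-methylpent-3-en-1-yl]-2,2,4-trimethylhex-4-enoate | C[Si](C)(C)OC(=O)C(C)(C)[C@@H](CC/C(C)=C\CO[Si](c1ccccc1)(c1ccccc1)C(C)(C)C)/C(C)=C/C | intermediate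
9 | (3S,4E)-3-[(3Z)-5-(TBDPSO)-3-methylpent-3-en-1-yl]-2,2,4-trimethylhex-4-enoic acid | OC(=O)C(C)(C)[C@@H](CC/C(C)=C\CO[Si](c1ccccc1)(c1ccccc1)C(C)(C)C)/C(C)=C/C | intermediate
10 | (3S,4E)-3-[(3Z)-5-(TBDPSO)-3-methylpent-3-en-1-yl]-2,2,4-trimethylhex-4-enoyl chloride | ClC(=O)C(C)(C)[C@@H](CC/C(C)=C\CO[Si](c1ccccc1)(c1ccccc1)C(C)(C)C)/C(C)=C/C | intermediate
11 | (5S,6E)-5-[(3Z)-5-(TBDPSO)-3-methylpent-3-en-1-yl]-4,4,6-trimethylocta-1,6-dien-3-one | C=CC(=O)C(C)(C)[C@@H](CC/C(C)=C\CO[Si](c1ccccc1)(c1ccccc1)C(C)(C)C)/C(C)=C/C | intermediate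
12 | (4S)-4-[(3Z)-5-(TBDPSO)-3-methylpent-3-en-1-yl]-3,5,5-trimethylcyclopent-2-en-1-one | O=C1C=C(C)[C@H](CC/C(C)=C\CO[Si](c2ccccc2)(c2ccccc2)C(C)(C)C)C1(C)C | intermediate
13 | (1S,4S,5S)-4-[(3Z)-5-(TBDPSO)-3-methylpent-3-en-1-yl]-3,3,5-trimethylbicyclo[3.1.0]hexan-2-one | O=C1[C@H]2C[C@@]2(C)[C@H](CC/C(C)=C\CO[Si](c3ccccc3)(c3ccccc3)C(C)(C)C)C1(C)C | intermediate
14 | (4aR,5S,8aS)-5-[(TBDPSO)methyl]-1,1,4a,6-tetramethyl-3,4,4a,5,8,8a-hexahydronaphthalen-2(1H)-one | CC(C)(C)[Si](c1ccccc1)(c1ccccc1)OC[C@H]1C(C)=CC[C@@H]2C(C)(C)C(=O)CC[C@]21C | intermediate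
15 | (2S,4aR,5S,8aS)-5-[(TBDPSO)methyl]-1,1,4a,6-tetramethyl-1,2,3,4,4a,5,8,8a-octahydronaphthalen-2-ol | CC(C)(C)[Si](c1ccccc1)(c1ccccc1)OC[C@H]1C(C)=CC[C@@H]2C(C)(C)[C@@H](O)CC[C@]21C | intermediate
16 | (2S,4aR,5S,8aS)-5-(hydroxymethyl)-1,1,4a,6-tetramethyl-1,2,3,4,4a,5,8,8a-octahydronaphthalen-2-ol | OC[C@H]1C(C)=CC[C@@H]2C(C)(C)[C@@H](O)CC[C@]21C | intermediate
17 | scopoletin, 7-hydroxy-6-methoxy-2H-chromen-2-one | COc1cc2ccc(=O)oc2cc1O | starting material
18 | 7-{[(1S,4aS,6S,8aR)-6-hydroxy-2,5,5,8a-tetramethyl-1,4,4a,5,6,7,8,8a-octahydronaphthalen-1-yl]methoxy}-6-methoxy-2H-chromen-2-one | COc1cc2ccc(=O)oc2cc1OC[C@H]1C(C)=CC[C@@H]2C(C)(C)[C@@H](O)CC[C@]21C | target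

Total step count: 11. Longest linear sequence: 11 steps (1 → 18); scopoletin 17 enters in the last step.

Steps most likely to fail

Step 8 (Proposed new method). The opening may proceed without capture by the alkene: the C10 cation may lose a proton (towards C1, or towards C5 with loss of the controlling stereocentre) or collect chloride. The external cyclopropane bond, which overlaps better with the carbonyl, may break instead, or the allylic silyl ether may ionise. After closure, the C8 cation may shed a methyl proton (exocyclic alkene), or ring B may close through a boat (C9 epimer). The fallback separates the two events, each by known chemistry; it sets out from 13 and comes back at 14. Compound 13 is opened with dry HCl (1 equiv, CH2Cl2/Et2O, −20 °C), the known ring-enlarging hydrohalide opening of a 5-alkylbicyclo[3.1.0]hexan-2-one at its tertiary bridgehead, to give the chloro ketone (3R,4R)-4-chloro-3-[(3Z)-5-(TBDPSO)-3-methylpent-3-en-1-yl]-2,2,4-trimethylcyclohexan-1-one F1. The tertiary chloride is then ionised (AgBF4 or SnCl4, 2,6-di-tert-butylpyridine, CH2Cl2, −78 °C) and the free C10 cation closes ring B in an ordinary tertiary-cation-initiated cation–olefin cyclisation, with the chain equatorial on C5 in a chair, to give 14. Addition of HCl to the chain alkene is the residual risk of this detour and would be limited by the low temperature and the single equivalent.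

Step 7. Conjugate addition of the ylide to the hindered β,β-disubstituted enone may be slower than γ-deprotonation, which would scramble C5 through the dienolate, or slower than attack at the carbonyl (epoxide formation). The fallback builds the cyclopropane stepwise; it sets out from 12 and comes back at 13. Copper-catalysed conjugate addition of (i-PrO)Me2SiCH2MgCl (CuBr·SMe2 cat., Me3SiCl, THF, −78 °C), anti to the side chain, should give the silylmethyl ketone (3R,4R)-3-[(3Z)-5-(TBDPSO)-3-methylpent-3-en-1-yl]-4-({dimethyl[(propan-2-yl)oxy]silyl}methyl)-2,2,4-trimethylcyclopentan-1-one F2. Tamao oxidation (KF, KHCO3, H2O2, THF/MeOH) gives the hydroxymethyl ketone (3S,4R)-3-[(3Z)-5-(TBDPSO)-3-methylpent-3-en-1-yl]-4-(hydroxymethyl)-2,2,4-trimethylcyclopentan-1-one F3. Mesylation (MsCl, Et3N) gives the mesylate (3S,4R)-3-[(3Z)-5-(TBDPSO)-3-methylpent-3-en-1-yl]-4-[(methanesulfonyloxy)methyl]-2,2,4-trimethylcyclopentan-1-one F4, and KOt-Bu (THF, 0 °C) closes the three-membered ring by intramolecular enolate alkylation to 13.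

Step 11. SN2 displacement at the β-branched, axial C11 alkoxyphosphonium may be too slow, so that the activated alcohol is diverted (alkylation of the hydrazide, elimination towards C9) or the diol is recovered. The fallback makes the ether bond at the aryl carbon instead of at C11; it sets out from 16 and 17 and comes back at 18. Scopoletin is converted (Tf2O, pyridine, CH2Cl2) into its triflate 6-methoxy-2-oxo-2H-chromen-7-yl trifluoromethanesulfonate F5, which is joined to the primary hydroxyl of 16 by palladium-catalysed C–O cross-coupling (Pd2(dba)3, t-BuBrettPhos, Cs2CO3, toluene, 80 °C) to give 18 directly; the hindered axial C3 hydroxyl should not couple.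

Further compounds

F1 | step 8 | (3R,4R)-4-chloro-3-[(3Z)-5-(TBDPSO)-3-methylpent-3-en-1-yl]-2,2,4-trimethylcyclohexan-1-one | O=C1CC[C@@](C)(Cl)[C@H](CC/C(C)=C\CO[Si](c2ccccc2)(c2ccccc2)C(C)(C)C)C1(C)C
F2 | step 7 | (3R,4R)-3-[(3Z)-5-(TBDPSO)-3-methylpent-3-en-1-yl]-4-({dimethyl[(propan-2-yl)oxy]silyl}methyl)-2,2,4-trimethylcyclopentan-1-one | O=C1C[C@@](C)(C[Si](C)(C)OC(C)C)[C@H](CC/C(C)=C\CO[Si](c2ccccc2)(c2ccccc2)C(C)(C)C)C1(C)C
F3 | step 7 | (3S,4R)-3-[(3Z)-5-(TBDPSO)-3-methylpent-3-en-1-yl]-4-(hydroxymethyl)-2,2,4-trimethylcyclopentan-1-one | O=C1C[C@@](C)(CO)[C@H](CC/C(C)=C\CO[Si](c2ccccc2)(c2ccccc2)C(C)(C)C)C1(C)C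
F4 | step 7 | (3S,4R)-3-[(3Z)-5-(TBDPSO)-3-methylpent-3-en-1-yl]-4-[(methanesulfonyloxy)methyl]-2,2,4-trimethylcyclopentan-1-one | O=C1C[C@@](C)(COS(C)(=O)=O)[C@H](CC/C(C)=C\CO[Si](c2ccccc2)(c2ccccc2)C(C)(C)C)C1(C)C
F5 | step 11 | 6-methoxy-2-oxo-2H-chromen-7-yl trifluoromethanesulfonate | COc1cc2ccc(=O)oc2cc1OS(=O)(=O)C(F)(F)F
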